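**Strategy.** Ring B is read as an aromatised cyclohexane-1,3-dione: its free hydroxyls at C3' and C5' stand in the 1,3-relationship of the dione oxygens, and the methoxy-bearing C2' is flanked by C1' and C3'. A malonate supplies C5'/C6'. An α-methoxy enone attached to C2 of a preformed 5,6,7-trimethoxychromone (rings A and C) supplies C1' to C4'. One Michael–Dieckmann operation forms C1'–C6' and C4'–C5', closes ring B and places all three ring-B oxygens without selective O-methylation. The malonate carries one tert-butyl ester, so the surplus carboxyl is removed by acid and not by hot alkali, which would endanger the chromone and the C2' methoxy group.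

Key step: step 5

Remark on the chemistry: the target has no stereocentre; the sp3 centres of 7, 10, 11, 12 and 13 form as unassigned mixtures and are destroyed later. The diones are drawn as keto tautomers although they should exist largely as enols.

**Step 1**
Reactants: 1 2'-hydroxy-4',5',6'-trimethoxyacetophenone; 2 ethyl acetate
Product: 4 5,6,7-trimethoxy-2-methylchromen-4-one, via aryl 1,3-diketone 3 (not isolated)
Conditions: NaH, THF, reflux; then conc. HCl, AcOH, 80 °C
Reagents that add atoms: none
Why: Claisen condensation of the acetophenone enolate with ethyl acetate gives the 1,3-diketone, and acid-catalysed cyclodehydration through the only free ortho-hydroxyl closes the pyranone (classical 2-methylchromone synthesis), so the 5,6,7-trimethoxy pattern is unambiguous.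

**Step 2**
Reactants: 4 5,6,7-trimethoxy-2-methylchromen-4-one
Product: 5 5,6,7-trimethoxy-4-oxochromene-2-carbaldehyde
Conditions: SeO2, 1,4-dioxane, reflux
Reagents that add atoms: selenium dioxide, O=[Se]=O
Why: Riley oxidation, in which the C2 methyl group is activated vinylogously by the C4 carbonyl (ene reaction, 2,3-sigmatropic shift, loss of selenium), is the established way from 2-methylchromones to chromone-2-carbaldehydes and leaves the methoxyarene untouched.

**Step 3**
Reactants: 6 dimethyl (1-diazo-2-oxopropyl)phosphonate
Product: 7 dimethyl (1-methoxy-2-oxopropyl)phosphonate (racemic)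
Conditions: MeOH, Rh2(OAc)4 (cat.), CH2Cl2, 40 °C
Reagents that add atoms: methanol, CO
Why: Rhodium-carbenoid O–H insertion, in which Rh2(OAc)4 converts the diazo compound into a carbenoid that inserts into the O–H bond of methanol, is a standard route to α-alkoxy phosphonates; the new centre is racemic and vanishes in step 4.

**Step 4**
Reactants: 5 5,6,7-trimethoxy-4-oxochromene-2-carbaldehyde; 7 dimethyl (1-methoxy-2-oxopropyl)phosphonate
Product: 8 (Z)-3-methoxy-4-(5,6,7-trimethoxy-4-oxochromen-2-yl)but-3-en-2-one
Conditions: LiCl, DBU, MeCN, 0 °C to rt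
Reagents that add atoms: none
Why: Horner–Wadsworth–Emmons olefination under mild LiCl/amine conditions tolerates the base-sensitive, strongly electrophilic aldehyde and fixes the methoxy group on C2' with no regiochemical choice; the (Z)-isomer (acetyl trans to the chromone) should predominate, and any (E)-isomer serves equally because C1' becomes sp3 in step 5.

**Step 5**
Reactants: 8 (Z)-3-methoxy-4-(5,6,7-trimethoxy-4-oxochromen-2-yl)but-3-en-2-one; 9 tert-butyl methyl malonate
Product: 11 tert-butyl 5-methoxy-2,4-dioxo-6-(5,6,7-trimethoxy-4-oxochromen-2-yl)cyclohexane-1-carboxylate (diastereomer mixture), via Michael adduct 10 (not isolated)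
Conditions: NaOMe (1.1 equiv), 9 (1.3 equiv), MeOH, 0 °C to 50 °C; then 1 M HCl, 0 °C
Reagents that add atoms: none
Why: The sodium enolate of 9 adds in a Michael reaction to C1' of 8, the β-carbon of the acetyl enone, to give adduct 10 (bond C1'–C6'); proton transfer then forms the methyl-ketone enolate, whose carbon C4' acylates on the methyl ester in a Dieckmann-type Claisen condensation (bond C4'–C5') with loss of methoxide. The closest known reaction type is the malonate Michael–Dieckmann annulation of α,β-unsaturated methyl ketones to 5-substituted cyclohexane-1,3-dione carboxylates, the usual entry to 5-substituted resorcinols. Ring B closes in a 6-exo-trig acyl substitution, and closure is made irreversible by deprotonation of 11 to its stabilised dione enolate, which also consumes the base. The three sp3 centres C1', C2' and C6' arise without control as an equilibrating mixture and need none, because all are erased on aromatisation. Site selectivity rests on reversibility: attack at the fully substituted chromone C2 or at the methoxy-bearing C2' is hindered and can revert, whereas only the C1' adduct can drain into the six-membered dione enolate; the ketone enolate should choose the methyl ester over the bulky tert-butyl ester. Using barely more than one equivalent of NaOMe leaves no free base to deprotonate C1' of the product, the pathway by which the C2' methoxide could be expelled.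

**Step 6**
Reactants: 11 tert-butyl 5-methoxy-2,4-dioxo-6-(5,6,7-trimethoxy-4-oxochromen-2-yl)cyclohexane-1-carboxylate
Product: 13 4-methoxy-5-(5,6,7-trimethoxy-4-oxochromen-2-yl)cyclohexane-1,3-dione, via keto acid 12 (not isolated)
Conditions: TFA, CH2Cl2, rt; then toluene, 60 °C
Reagents that add atoms: none
Why: Acidolysis of the tert-butyl ester (loss of isobutene) frees the β-keto acid, which decarboxylates through the usual cyclic transition state on gentle warming; the base-free medium keeps the pyranone closed and cannot generate the C1' carbanion that would expel the C2' methoxy group.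

**Step 7**
Reactants: 13 4-methoxy-5-(5,6,7-trimethoxy-4-oxochromen-2-yl)cyclohexane-1,3-dione
Product: 14 2-(3,5-dihydroxy-2-methoxyphenyl)-5,6,7-trimethoxychromen-4-one
Conditions: Pd/C (10% Pd on carbon), diglyme, 150 °C, argon stream
Reagents that add atoms: none
Why: Catalytic dehydrogenation of a cyclohexane-1,3-dione over Pd/C is the classical aromatisation of dihydroresorcinols to resorcinols; under neutral conditions with hydrogen swept out, two ring hydrogens are removed on the metal while the C2' methoxy group stays, and the flavone core, the aryl ethers and the electron-rich product are stable to this non-oxidising medium.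

**Step 8**
Reactants: 14 2-(3,5-dihydroxy-2-methoxyphenyl)-5,6,7-trimethoxychromen-4-one
Product: 15 2-(3,5-dihydroxy-2-methoxyphenyl)-5-hydroxy-6,7-dimethoxychromen-4-one (target)
Conditions: BCl3 (3.5 equiv), CH2Cl2, −78 to 0 °C; then H2O
Reagents that add atoms: none
Why: Chelation-controlled ether cleavage, in which BCl3 bridges the C4 carbonyl and the peri C5 methoxy oxygen in a six-membered chelate and chloride removes only that methyl group, is the standard selective 5-O-demethylation of polymethoxyflavones; the C6, C7 and C2' ethers lack a carbonyl partner at low temperature.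

**Compound list**
1 | 2'-hydroxy-4',5',6'-trimethoxyacetophenone | CC(=O)c1c(O)cc(OC)c(OC)c1OC | starting material
2 | ethyl acetate | CCOC(C)=O | starting material
3 | 1-(2-hydroxy-4,5,6-trimethoxyphenyl)butane-1,3-dione | CC(=O)CC(=O)c1c(O)cc(OC)c(OC)c1OC | intermediate (not isolated)
4 | 5,6,7-trimethoxy-2-methylchromen-4-one | Cc1cc(=O)c2c(OC)c(OC)c(OC)cc2o1 | intermediate
5 | 5,6,7-trimethoxy-4-oxochromene-2-carbaldehyde | O=Cc1cc(=O)c2c(OC)c(OC)c(OC)cc2o1 | intermediate
6 | dimethyl (1-diazo-2-oxopropyl)phosphonate | CC(=O)C(=[N+]=[N-])P(=O)(OC)OC | starting material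
7 | dimethyl (1-methoxy-2-oxopropyl)phosphonate (racemic) | CC(=O)C(OC)P(=O)(OC)OC | intermediate
8 | (Z)-3-methoxy-4-(5,6,7-trimethoxy-4-oxochromen-2-yl)but-3-en-2-one | CC(=O)/C(OC)=C/c1cc(=O)c2c(OC)c(OC)c(OC)cc2o1 | intermediate (key-step precursor)
9 | tert-butyl methyl malonate | COC(=O)CC(=O)OC(C)(C)C | starting material
10 | 1-tert-butyl 3-methyl 2-[2-methoxy-3-oxo-1-(5,6,7-trimethoxy-4-oxochromen-2-yl)butyl]propanedioate (diastereomer mixture) | COC(=O)C(C(=O)OC(C)(C)C)C(C(OC)C(C)=O)c1cc(=O)c2c(OC)c(OC)c(OC)cc2o1 | intermediate (not isolated)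
11 | tert-butyl 5-methoxy-2,4-dioxo-6-(5,6,7-trimethoxy-4-oxochromen-2-yl)cyclohexane-1-carboxylate (diastereomer mixture) | CC(C)(C)OC(=O)C1C(=O)CC(=O)C(OC)C1c1cc(=O)c2c(OC)c(OC)c(OC)cc2o1 | intermediate (key-step product)
12 | 5-methoxy-2,4-dioxo-6-(5,6,7-trimethoxy-4-oxochromen-2-yl)cyclohexane-1-carboxylic acid (diastereomer mixture) | OC(=O)C1C(=O)CC(=O)C(OC)C1c1cc(=O)c2c(OC)c(OC)c(OC)cc2o1 | intermediate (not isolated)
13 | 4-methoxy-5-(5,6,7-trimethoxy-4-oxochromen-2-yl)cyclohexane-1,3-dione (diastereomer mixture) | COC1C(=O)CC(=O)CC1c1cc(=O)c2c(OC)c(OC)c(OC)cc2o1 | intermediate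
14 | 2-(3,5-dihydroxy-2-methoxyphenyl)-5,6,7-trimethoxychromen-4-one | COc1cc2oc(-c3cc(O)cc(O)c3OC)cc(=O)c2c(OC)c1OC | intermediate
15 | 2-(3,5-dihydroxy-2-methoxyphenyl)-5-hydroxy-6,7-dimethoxychromen-4-one | COc1cc2oc(-c3cc(O)cc(O)c3OC)cc(=O)c2c(O)c1OC | target

**Step count.** Total: 8 steps. Longest linear sequence: 7 steps (steps 1, 2, 4, 5, 6, 7, 8); step 3 is a side branch.

**Steps most likely to fail**

Step 5. The conjugate addition may stall or go astray, because the C2' methoxy group pushes electron density onto C1' and the chromone offers competing electrophilic sites, or the adduct may revert before ring closure. The fallback sets out from aldehyde 5 and malonate 9 and reverses the roles of donor and acceptor. Knoevenagel condensation (TiCl4, pyridine, THF, 0 °C) should give tert-butyl methyl 2-[(5,6,7-trimethoxy-4-oxochromen-2-yl)methylidene]propanedioate F1, a doubly activated acceptor whose only β-carbon is C1'. Enamine-catalysed Michael addition of methoxyacetone (pyrrolidine/AcOH cat., DMSO, rt), which reacts at its methoxy-bearing carbon, forms the C1'–C2' bond and delivers adduct 10, now isolated. NaOMe in MeOH then closes 10 to 11, where the route is rejoined.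

Step 7. Thermal loss of methanol through C1' (a vinylogous β-elimination that also aromatises) may compete with hydrogen loss, or dehydrogenation may be sluggish. The fallback sets out from 13 and replaces catalytic dehydrogenation by hydride abstraction from an electron-rich diene at low temperature. Soft enolisation (TBSOTf, Et3N, CH2Cl2, −78 to 0 °C) should give 2-[3,5-bis(tert-butyldimethylsilyloxy)-2-methoxycyclohexa-3,5-dien-1-yl]-5,6,7-trimethoxychromen-4-one F2. DDQ (1 equiv, CH2Cl2, 0 °C) removes hydride from C1' and a proton from C2' to give 2-[3,5-bis(tert-butyldimethylsilyloxy)-2-methoxyphenyl]-5,6,7-trimethoxychromen-4-one F3. Desilylation (TBAF, AcOH, THF, 0 °C) returns to 14.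

Step 8. Over-demethylation is possible: once boron is bound to O5 or to the ring-B phenoxides, it may assist cleavage of the neighbouring C6 or C2' methyl ether. The fallback sets out from 14 and masks the ring-B phenols first. Acetylation (Ac2O, pyridine, rt) gives 2-(3,5-diacetoxy-2-methoxyphenyl)-5,6,7-trimethoxychromen-4-one F4. BCl3 (CH2Cl2, −78 to 0 °C) then cleaves only the chelated C5 ether to give 2-(3,5-diacetoxy-2-methoxyphenyl)-5-hydroxy-6,7-dimethoxychromen-4-one F5. Mild methanolysis (K2CO3, MeOH, 0 °C) returns to the route at target 15.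

**Further compounds**
F1 | step 5 | tert-butyl methyl 2-[(5,6,7-trimethoxy-4-oxochromen-2-yl)methylidene]propanedioate (E/Z mixture) | COC(=O)C(=Cc1cc(=O)c2c(OC)c(OC)c(OC)cc2o1)C(=O)OC(C)(C)C
F2 | step 7 | 2-[3,5-bis(tert-butyldimethylsilyloxy)-2-methoxycyclohexa-3,5-dien-1-yl]-5,6,7-trimethoxychromen-4-one (diastereomer mixture) | COC1C(O[Si](C)(C)C(C)(C)C)=CC(O[Si](C)(C)C(C)(C)C)=CC1c1cc(=O)c2c(OC)c(OC)c(OC)cc2o1
F3 | step 7 | 2-[3,5-bis(tert-butyldimethylsilyloxy)-2-methoxyphenyl]-5,6,7-trimethoxychromen-4-one | COc1c(O[Si](C)(C)C(C)(C)C)cc(O[Si](C)(C)C(C)(C)C)cc1-c1cc(=O)c2c(OC)c(OC)c(OC)cc2o1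
F4 | step 8 | 2-(3,5-diacetoxy-2-methoxyphenyl)-5,6,7-trimethoxychromen-4-one | COc1cc2oc(-c3cc(OC(C)=O)cc(OC(C)=O)c3OC)cc(=O)c2c(OC)c1OC
F5 | step 8 | 2-(3,5-diacetoxy-2-methoxyphenyl)-5-hydroxy-6,7-dimethoxychromen-4-one | COc1cc2oc(-c3cc(OC(C)=O)cc(OC(C)=O)c3OC)cc(=O)c2c(O)c1OC
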